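## Analysis of the target

The target is a biflavonoid in which a flavanone (rings A, C and B, unprimed atoms) is joined through C3 to C3'' of a flavone (rings A'', C'' and B'', double-primed atoms). Both halves carry the 5,7,4'-trihydroxy pattern. The two chromane cores meet in a single hindered C(sp3)–C(sp2) bond, C3–C3'', flanked by the C4 and C4'' carbonyls and by both para-hydroxyphenyl rings. The only stereocentres are the adjacent C2 (S) and C3 (R) of ring C; they are trans, with the C2 aryl and the C3 flavonyl group both equatorial, which is the thermodynamically preferred arrangement. C3 is alpha to the C4 ketone and can be corrected by epimerisation, so the real stereochemical task is the absolute configuration at C2, a benzylic ether carbon whose configuration is lost whenever ring C opens by retro-oxa-Michael reaction. Sensitive features are the six phenols, the base-labile flavanone ring and the benzylic O1–C2 bond; in addition, the two halves differ only in the oxidation level of one C2–C3 bond, so a symmetrical intermediate would have to be desymmetrised. The strategy rests on two facts: C4 is an aryl ketone carbon bonded to C3, and C3 lies beta to both C2'' and C4'' once ring C'' is opened to its 1,3-diketone, so C3–C4 is the bond an acyl-anion equivalent at the ring A aldehyde carbon forms by conjugate addition. In that open precursor the C2 hydrogen is benzylic, alpha to O1 and gamma to two carbonyls, so C2 can be racemised before ring C closes and is fixed afterwards.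

## Retrosynthetic reasoning

**20 to 19.** The six O–benzyl bonds are cut last. Benzyl ethers survive base, hydride, carbene catalysis and methanolic acid, and come off together by hydrogenolysis, which touches neither stereocentre.

**19 to 17 (through 18).** The O1''–C2'' bond of the flavone is cut, leaving a 2-hydroxyaryl 1,3-diketone. Ring C'' is postponed because the open diketone is what makes C3 electrophilic and C2–H acidic one step earlier. The one phenol of ring A'' that will become O1'' carries a methoxymethyl ether, so that acid can free it selectively and close the pyranone while the benzyl ethers stay on. Closing the flavone before hydrogenolysis also means that only deactivated, vinylogous-ester-type carbonyls are present when hydrogen is used.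

**17 to 16.** The C3–C4 bond is cut. This is the only disconnection that removes ring C and both stereocentres at once without passing through a chalcone, whose ring closure is reversible. The forward reaction must turn the ring A aldehyde carbon of 16 into a nucleophile with a chiral carbene, add it to C3 of the alkylidene diketone, and do so on one C2 enantiomer of a substrate that racemises under the same conditions.

**16 to 9 and 14 (through 15).** The C3=C3'' double bond is cut by a retro-condensation between an aldehyde and the active methylene of a 1,3-diketone. During the condensation the ring A aldehyde is masked as the dimethyl acetal 15, so that only the side-chain aldehyde of 9 is present; mild aqueous acid then uncovers it.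

**14 to 12 and 13, and back to 10.** The diketone is cut between C3'' and C2'' (crossed ester condensation of a methyl ketone with a non-enolisable ester). Ketone 12 comes from 10 through 11 by benzylation of the two unchelated hydroxyls and methoxymethylation of the chelated one.

**9 to 8, 7, and then 2 and 6.** The aldehyde is traced to the ester 8 (partial reduction), the acetal to the free aldehyde 7, and the O1–C2 ether bond is cut to phenol 2 and the alpha-bromo ester 6. The acetal is placed after the ether bond is made: an acetal of the free ortho-hydroxy aldehyde 2 would ionise easily, whereas the free aldehyde of 2 tolerates a carbonate-mediated etherification.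

**6 to 4 and 3 (through 5); 2 to 1.** The bromide is introduced by ionic bromination of the silyl ketene acetal 5 of ester 4, which comes from acid 3. Phenol 2 comes from 1 by benzylation that leaves the chelated hydroxyl free.

## Alternatives that were turned down

**Alternative 1: both phloroglucinol rings made by polyketide-type folding.**
- Disconnection: rings A and A'' are opened at C4a–C5 and C4a''–C5'' and the pyranone at O1''–C2'', leading back to an acyclic core with two triketo ester chains and a beta-methoxy enone.
- Forward key step: Mg(OMe)2 in methanol would close each chain by Claisen condensation and let the new phenoxide displace methoxide at C2'', giving (E)-3-[4-(benzyloxy)phenyl]-2-{2-[4-(benzyloxy)phenyl]-5,7-dihydroxy-4-oxo-4H-chromen-3-yl}-1-(2,4,6-trihydroxyphenyl)prop-2-en-1-one, A1.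
- For it: three rings and three bonds in one operation, and almost no phenol protection (A1 carries only two benzyl ethers). On ring count per step and protecting-group economy it is stronger than the chosen route.
- Against it: the acyclic precursor has many acidic sites and several competing closure modes (aldol instead of Claisen, pyrone formation, retro-Claisen), and assembling two such chains on a congested core is long. A1 is achiral. Its ketone ring has two ortho hydroxyls, so ring C would close spontaneously and without facial control, and the problem of C2 remains unsolved.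
- Comparison: the chosen route buys both aromatic rings from commercial phloroglucinol derivatives with fixed regiochemistry and creates both stereocentres in the bond-forming step.

**Alternative 2: two-directional flavone synthesis through a symmetrical biflavone.**
- Disconnection: C2–C3 and C2''–C3'' are cut by reversing an O-to-C acyl shift in a symmetrical precursor whose two phenol oxygens carry the aroyl groups.
- Forward key step: LiN(SiMe3)2 would effect a double Baker–Venkataraman rearrangement and H2SO4 in acetic acid would close both pyranones, giving 5,5'',7,7''-tetrakis(benzyloxy)-2,2''-bis[4-(benzyloxy)phenyl]-3,3''-bi(4H-chromen-4-one), A2.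
- For it: every reaction up to A2 is established, and symmetry halves the number of operations. On methodological risk up to the key step and on step economy it is stronger.
- Against it: A2 has no stereocentre. The target then requires saturation of exactly one of two equivalent, tetrasubstituted, electron-rich and shielded C2=C3 bonds with control of two stereocentres, without reducing the second ring or a carbonyl. No dependable reaction type exists for this.
- Comparison: the hardest selectivity problem would fall on the most advanced material. The chosen route differentiates the two halves by construction (one enters as aldehyde and ether, the other as diketone) and needs no late redox discrimination.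

**Alternative 3: enantioselective oxa-Michael closure of ring C.**
- Disconnection: O1–C2 is cut, opening ring C to an achiral 2'-hydroxy enone that already carries the flavone at its alpha-carbon.
- Forward key step: N-[3,5-bis(trifluoromethyl)phenyl]-N'-(6'-methoxycinchonan-9-yl)thiourea (of the 9-epi-quinine or 9-epi-quinidine series, whichever pseudoenantiomer leads to 2S) would deliver the phenol to C2 and a proton to C3, giving the hexabenzyl ether A3 (identical with 19).
- For it: the substrate is achiral, so no racemisation has to keep pace with ring closure. The catalytic mode is closer to precedent for flavanone formation, and A3 is one step from the target. On these three points it is as strong as or stronger than the chosen route.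
- Against it: C2 of this enone bears an electron-rich 4-(benzyloxy)phenyl group and is a poor acceptor. The bulky flavonyl group on the alpha-carbon twists the enone. Above all, the closure is reversible under the same amine catalyst, so the configuration at C2 in A3 stays exposed to the reverse reaction and can erode.
- Comparison: the chosen route closes ring C by an irreversible C–C bond formation onto a doubly activated acceptor. Once the ring is closed, O1–C2 never has to be kinetically labile.

Key step: step 11

Remarks on the chemistry:
- Flavonoid locants are used throughout; open-chain intermediates keep the locants their atoms will have in the target.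
- All compounds with a C2 centre before step 11 are racemic.
- The sense of induction of the aminoindanol-derived carbene on a 2-substituted substrate is to be settled in a first screen. The route is written for the enantiomer of the salt that favours the 2S series.

## Route

Step 1
Reactants: 1 2,4,6-trihydroxybenzaldehyde
Product: 2 2,4-bis(benzyloxy)-6-hydroxybenzaldehyde
Conditions: BnBr (2.1 equiv), K2CO3, DMF, 0 °C to rt
Reagents that add atoms: benzyl bromide, BrCc1ccccc1
Why: Williamson ether synthesis; the 4-hydroxyl and one of the two equivalent ortho hydroxyls react, while the last ortho hydroxyl, held in a hydrogen bond to the aldehyde, is much less nucleophilic and should survive with two equivalents of halide.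

Step 2
Reactants: 3 4-(benzyloxy)phenylacetic acid
Product: 4 methyl 2-[4-(benzyloxy)phenyl]acetate
Conditions: MeOH, H2SO4 (cat.), reflux
Reagents that add atoms: methanol, CO
Why: Fischer esterification; the benzyl ether is stable to catalytic acid in methanol.

Step 3
Reactants: 4 methyl 2-[4-(benzyloxy)phenyl]acetate
Product: 6 methyl 2-[4-(benzyloxy)phenyl]-2-bromoacetate (racemic), via silyl ketene acetal 5 (not isolated)
Conditions: LiN(SiMe3)2, Me3SiCl, THF, −78 °C; then NBS, −78 to 0 °C
Reagents that add atoms: N-bromosuccinimide, O=C1CCC(=O)N1Br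
Why: The ester is trapped as its silyl ketene acetal, which NBS brominates at carbon; this ionic alpha-bromination avoids radical attack at the benzyl ether methylene and the alkylation of a free enolate by the product.

Step 4
Reactants: 2 2,4-bis(benzyloxy)-6-hydroxybenzaldehyde; 6 methyl 2-[4-(benzyloxy)phenyl]-2-bromoacetate
Product: 7 methyl 2-[3,5-bis(benzyloxy)-2-formylphenoxy]-2-[4-(benzyloxy)phenyl]acetate (racemic)
Conditions: K2CO3, DMF, rt
Reagents that add atoms: none
Why: Williamson ether synthesis by SN2 attack of the phenoxide on a benzylic alpha-bromo ester, which forms O1–C2. The mild carbonate base at room temperature and the poor electrophilicity of the trioxygenated aldehyde should keep intramolecular aldol addition, which cannot dehydrate and is reversible, in check.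

Step 5
Reactants: 7 methyl 2-[3,5-bis(benzyloxy)-2-formylphenoxy]-2-[4-(benzyloxy)phenyl]acetate
Product: 8 methyl 2-[3,5-bis(benzyloxy)-2-(dimethoxymethyl)phenoxy]-2-[4-(benzyloxy)phenyl]acetate (racemic)
Conditions: HC(OMe)3 (5 equiv), pyridinium p-toluenesulfonate (cat.), CH2Cl2, rt; then Et3N
Reagents that add atoms: trimethyl orthoformate, COC(OC)OC
Why: Acid-catalysed acetalisation in which the orthoformate supplies the methoxy groups and removes the water equivalent; the mask is needed so that the ester can be reduced next, and it is put on after the ether bond because the acetal of the free ortho-hydroxy aldehyde would ionise readily.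

Step 6
Reactants: 8 methyl 2-[3,5-bis(benzyloxy)-2-(dimethoxymethyl)phenoxy]-2-[4-(benzyloxy)phenyl]acetate
Product: 9 2-[3,5-bis(benzyloxy)-2-(dimethoxymethyl)phenoxy]-2-[4-(benzyloxy)phenyl]acetaldehyde (racemic)
Conditions: i-Bu2AlH (1.1 equiv), toluene, −78 °C; MeOH, aq. potassium sodium tartrate
Reagents that add atoms: none
Why: Partial reduction of an ester with i-Bu2AlH; the alpha-aryloxy ester gives a chelated aluminium hemiacetal that is stable at −78 °C and releases the aldehyde only on work-up, and the acetal should be inert to the hydride at this temperature. The aldehyde is used at once.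

Step 7
Reactants: 10 2',4',6'-trihydroxyacetophenone
Product: 11 1-[2,4-bis(benzyloxy)-6-hydroxyphenyl]ethan-1-one
Conditions: BnBr (2.1 equiv), K2CO3, DMF, rt
Reagents that add atoms: benzyl bromide, BrCc1ccccc1
Why: Williamson ether synthesis with the same selectivity as in step 1; the hydroxyl chelated to the ketone stays free.

Step 8
Reactants: 11 1-[2,4-bis(benzyloxy)-6-hydroxyphenyl]ethan-1-one
Product: 12 1-[2,4-bis(benzyloxy)-6-(methoxymethoxy)phenyl]ethan-1-one
Conditions: NaH, MeOCH2Cl, DMF, 0 °C to rt
Reagents that add atoms: chloromethyl methyl ether, COCCl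
Why: Williamson-type alkylation of the sodium phenoxide, whose formation breaks the hydrogen bond to the ketone; the methoxymethyl ether is orthogonal to the benzyl ethers, so this one phenol can be freed later by acid.

Step 9
Reactants: 12 1-[2,4-bis(benzyloxy)-6-(methoxymethoxy)phenyl]ethan-1-one; 13 methyl 4-(benzyloxy)benzoate
Product: 14 1-[2,4-bis(benzyloxy)-6-(methoxymethoxy)phenyl]-3-[4-(benzyloxy)phenyl]propane-1,3-dione
Conditions: NaH (2.5 equiv), THF, 65 °C; then AcOH, 0 °C
Reagents that add atoms: none
Why: Crossed Claisen condensation of the ketone enolate with a non-enolisable ester; deprotonation of the 1,3-diketone product drives the equilibrium.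

Step 10
Reactants: 9 2-[3,5-bis(benzyloxy)-2-(dimethoxymethyl)phenoxy]-2-[4-(benzyloxy)phenyl]acetaldehyde; 14 1-[2,4-bis(benzyloxy)-6-(methoxymethoxy)phenyl]-3-[4-(benzyloxy)phenyl]propane-1,3-dione
Product: 16 2,4-bis(benzyloxy)-6-{[3-[4-(benzyloxy)benzoyl]-1-[4-(benzyloxy)phenyl]-4-[2,4-bis(benzyloxy)-6-(methoxymethoxy)phenyl]-4-oxobut-2-en-1-yl]oxy}benzaldehyde (racemic at C2; alkene geometry mixed), via dimethyl acetal 15 (not isolated)
Conditions: piperidine (0.2 equiv), AcOH (0.2 equiv), 4 Å MS, CH2Cl2, rt; then pyridinium p-toluenesulfonate, acetone/H2O, rt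
Reagents that add atoms: water, O
Why: Knoevenagel condensation through the iminium ion of the reactive alpha-aryloxy aldehyde, the usual entry to 2-alkylidene-1,3-diaryl-1,3-diketones; any deconjugated enol-ether isomer is acceptable because base returns it to the same dienolate in step 11. The very electron-rich benzaldehyde dimethyl acetal is then hydrolysed under conditions too mild to cleave the aryl methoxymethyl ether or the benzyl ethers.

Step 11
Reactants: 16 2,4-bis(benzyloxy)-6-{[3-[4-(benzyloxy)benzoyl]-1-[4-(benzyloxy)phenyl]-4-[2,4-bis(benzyloxy)-6-(methoxymethoxy)phenyl]-4-oxobut-2-en-1-yl]oxy}benzaldehyde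
Product: 17 (2S,3R)-5,7-bis(benzyloxy)-2-[4-(benzyloxy)phenyl]-3-{1-[4-(benzyloxy)phenyl]-3-[2,4-bis(benzyloxy)-6-(methoxymethoxy)phenyl]-1,3-dioxopropan-2-yl}chroman-4-one (diketone methine labile, not defined)
Conditions: cis-2-(pentafluorophenyl)-5a,10b-dihydro-4H,6H-indeno[2,1-b][1,2,4]triazolo[4,3-d][1,4]oxazin-2-ium tetrafluoroborate (20 mol %, the enantiomer giving the 2S,3R chromanone), i-Pr2NEt (1 equiv), toluene, 25 °C
Reagents that add atoms: none
Why: Proposed new method: the carbene freed from the triazolium salt by i-Pr2NEt adds to the ring A aldehyde, proton transfer gives the hydroxy-enamine (an acyl-anion equivalent), this adds to C3, the beta-carbon of the doubly activated alkylidene diketone, and collapse of the adduct releases the carbene and leaves the C4 ketone; the closest known reaction type is the triazolylidene-catalysed enantioselective intramolecular Stetter reaction of salicylaldehyde-derived acceptors to chroman-4-ones, which has not been run as a dynamic kinetic resolution of a substrate with a stereocentre at C2. Ring C closes in the 6-exo-trig mode, C4 attacking C3 while the C3=C3'' double bond lies outside the new ring. C3 is set in the C–C bond-forming event by the catalyst, whose fused aminoindanol wall leaves one face of the hydroxy-enamine open; the E or Z geometry of the acceptor does not change the outcome because both substituents on C3'' are acyl groups. C2 is not created but selected: its hydrogen is benzylic, alpha to O1 and gamma to two carbonyls, so the amine interconverts the C2 enantiomers through the dienolate (the deconjugated enol-ether tautomer feeds the same dienolate), and only the enantiomer that can place its C2 aryl group pseudo-equatorial and anti to the forming C3–C4 bond in the catalyst-preferred transition state should cyclise quickly. The step needs a large rate ratio between the two C2 enantiomers, racemisation faster than ring closure, and conjugate addition faster than benzoin or aldol processes. Racemisation is favoured by the acidity of C2–H together with the slow carbene addition to a di-ortho-oxygenated, electron-rich aldehyde, and conjugate addition by the high electrophilicity of the alkylidene 1,3-diketone and the reversibility of an aldol adduct that cannot dehydrate. After closure C2 is no longer vinylogously acidic, the most acidic site of 17 is the spectator diketone methine, and C3, alpha to the C4 ketone, can settle into the trans (2S,3R) arrangement with both large groups equatorial.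

Step 12
Reactants: 17 (2S,3R)-5,7-bis(benzyloxy)-2-[4-(benzyloxy)phenyl]-3-{1-[4-(benzyloxy)phenyl]-3-[2,4-bis(benzyloxy)-6-(methoxymethoxy)phenyl]-1,3-dioxopropan-2-yl}chroman-4-one
Product: 19 (2S,3R)-5,7-bis(benzyloxy)-3-{5,7-bis(benzyloxy)-2-[4-(benzyloxy)phenyl]-4-oxo-4H-chromen-3-yl}-2-[4-(benzyloxy)phenyl]chroman-4-one, via hydroxyaryl diketone 18 (not isolated)
Conditions: HCl (1.25 M in MeOH), THF, 45 °C
Reagents that add atoms: none
Why: Acidic methanolysis removes the methoxymethyl ether, and the freed phenol adds to the 4-(benzyloxy)benzoyl carbonyl and loses water (cyclodehydration of a 2-hydroxyaryl 1,3-diketone, the closing stage of a Baker–Venkataraman flavone synthesis), forming O1''–C2''. C2 is not involved, and C3, still alpha to the C4 ketone, keeps the trans arrangement; loss of a benzyl ether here would be of no consequence.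

Step 13
Reactants: 19 (2S,3R)-5,7-bis(benzyloxy)-3-{5,7-bis(benzyloxy)-2-[4-(benzyloxy)phenyl]-4-oxo-4H-chromen-3-yl}-2-[4-(benzyloxy)phenyl]chroman-4-one
Product: 20 (2S,3R)-3-[5,7-dihydroxy-2-(4-hydroxyphenyl)-4-oxo-4H-chromen-3-yl]-5,7-dihydroxy-2-(4-hydroxyphenyl)chroman-4-one
Conditions: H2 (1 atm), palladium on carbon (Pd/C, 10 %), THF/MeOH, rt
Reagents that add atoms: none
Why: Hydrogenolysis of the six benzyl ethers over palladium; both carbonyls are deactivated vinylogous esters and the tetrasubstituted flavone alkene is not reduced, and stopping at the calculated hydrogen uptake should spare the benzylic O1–C2 bond.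

## Compound list

1 | 2,4,6-trihydroxybenzaldehyde | O=Cc1c(O)cc(O)cc1O | starting material
2 | 2,4-bis(benzyloxy)-6-hydroxybenzaldehyde | O=Cc1c(O)cc(OCc2ccccc2)cc1OCc1ccccc1 | intermediate
3 | 4-(benzyloxy)phenylacetic acid | OC(=O)Cc1ccc(OCc2ccccc2)cc1 | starting material
4 | methyl 2-[4-(benzyloxy)phenyl]acetate | COC(=O)Cc1ccc(OCc2ccccc2)cc1 | intermediate
5 | {[2-(4-benzyloxyphenyl)-1-methoxyethenyl]oxy}trimethylsilane (silyl ketene acetal, geometry not defined, not isolated) | COC(O[Si](C)(C)C)=Cc1ccc(OCc2ccccc2)cc1 | intermediate
6 | methyl 2-[4-(benzyloxy)phenyl]-2-bromoacetate (racemic) | COC(=O)C(Br)c1ccc(OCc2ccccc2)cc1 | intermediate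
7 | methyl 2-[3,5-bis(benzyloxy)-2-formylphenoxy]-2-[4-(benzyloxy)phenyl]acetate (racemic) | COC(=O)C(Oc1cc(OCc2ccccc2)cc(OCc2ccccc2)c1C=O)c1ccc(OCc2ccccc2)cc1 | intermediate
8 | methyl 2-[3,5-bis(benzyloxy)-2-(dimethoxymethyl)phenoxy]-2-[4-(benzyloxy)phenyl]acetate (racemic) | COC(=O)C(Oc1cc(OCc2ccccc2)cc(OCc2ccccc2)c1C(OC)OC)c1ccc(OCc2ccccc2)cc1 | intermediate
9 | 2-[3,5-bis(benzyloxy)-2-(dimethoxymethyl)phenoxy]-2-[4-(benzyloxy)phenyl]acetaldehyde (racemic) | O=CC(Oc1cc(OCc2ccccc2)cc(OCc2ccccc2)c1C(OC)OC)c1ccc(OCc2ccccc2)cc1 | intermediate
10 | 2',4',6'-trihydroxyacetophenone | CC(=O)c1c(O)cc(O)cc1O | starting material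
11 | 1-[2,4-bis(benzyloxy)-6-hydroxyphenyl]ethan-1-one | CC(=O)c1c(O)cc(OCc2ccccc2)cc1OCc1ccccc1 | intermediate
12 | 1-[2,4-bis(benzyloxy)-6-(methoxymethoxy)phenyl]ethan-1-one | CC(=O)c1c(OCOC)cc(OCc2ccccc2)cc1OCc1ccccc1 | intermediate
13 | methyl 4-(benzyloxy)benzoate | COC(=O)c1ccc(OCc2ccccc2)cc1 | starting material
14 | 1-[2,4-bis(benzyloxy)-6-(methoxymethoxy)phenyl]-3-[4-(benzyloxy)phenyl]propane-1,3-dione | O=C(CC(=O)c1ccc(OCc2ccccc2)cc1)c1c(OCOC)cc(OCc2ccccc2)cc1OCc1ccccc1 | intermediate
15 | 2-[4-(benzyloxy)benzoyl]-1-[2,4-bis(benzyloxy)-6-(methoxymethoxy)phenyl]-4-[3,5-bis(benzyloxy)-2-(dimethoxymethyl)phenoxy]-4-[4-(benzyloxy)phenyl]but-2-en-1-one (racemic, geometry mixed, not isolated) | COC(OC)c1c(OC(C=C(C(=O)c2ccc(OCc3ccccc3)cc2)C(=O)c2c(OCOC)cc(OCc3ccccc3)cc2OCc2ccccc2)c2ccc(OCc3ccccc3)cc2)cc(OCc2ccccc2)cc1OCc1ccccc1 | intermediate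
16 | 2,4-bis(benzyloxy)-6-{[3-[4-(benzyloxy)benzoyl]-1-[4-(benzyloxy)phenyl]-4-[2,4-bis(benzyloxy)-6-(methoxymethoxy)phenyl]-4-oxobut-2-en-1-yl]oxy}benzaldehyde (racemic at C2, geometry mixed) | O=Cc1c(OC(C=C(C(=O)c2ccc(OCc3ccccc3)cc2)C(=O)c2c(OCOC)cc(OCc3ccccc3)cc2OCc2ccccc2)c2ccc(OCc3ccccc3)cc2)cc(OCc2ccccc2)cc1OCc1ccccc1 | intermediate
17 | (2S,3R)-5,7-bis(benzyloxy)-2-[4-(benzyloxy)phenyl]-3-{1-[4-(benzyloxy)phenyl]-3-[2,4-bis(benzyloxy)-6-(methoxymethoxy)phenyl]-1,3-dioxopropan-2-yl}chroman-4-one | O=C1c2c(OCc3ccccc3)cc(OCc3ccccc3)cc2O[C@H](c2ccc(OCc3ccccc3)cc2)[C@H]1C(C(=O)c1ccc(OCc2ccccc2)cc1)C(=O)c1c(OCOC)cc(OCc2ccccc2)cc1OCc1ccccc1 | intermediate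
18 | (2S,3R)-5,7-bis(benzyloxy)-2-[4-(benzyloxy)phenyl]-3-{1-[4-(benzyloxy)phenyl]-3-[2,4-bis(benzyloxy)-6-hydroxyphenyl]-1,3-dioxopropan-2-yl}chroman-4-one (not isolated) | O=C1c2c(OCc3ccccc3)cc(OCc3ccccc3)cc2O[C@H](c2ccc(OCc3ccccc3)cc2)[C@H]1C(C(=O)c1ccc(OCc2ccccc2)cc1)C(=O)c1c(O)cc(OCc2ccccc2)cc1OCc1ccccc1 | intermediate
19 | (2S,3R)-5,7-bis(benzyloxy)-3-{5,7-bis(benzyloxy)-2-[4-(benzyloxy)phenyl]-4-oxo-4H-chromen-3-yl}-2-[4-(benzyloxy)phenyl]chroman-4-one | O=C1c2c(OCc3ccccc3)cc(OCc3ccccc3)cc2O[C@H](c2ccc(OCc3ccccc3)cc2)[C@H]1c1c(-c2ccc(OCc3ccccc3)cc2)oc2cc(OCc3ccccc3)cc(OCc3ccccc3)c2c1=O | intermediate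
20 | (2S,3R)-3-[5,7-dihydroxy-2-(4-hydroxyphenyl)-4-oxo-4H-chromen-3-yl]-5,7-dihydroxy-2-(4-hydroxyphenyl)chroman-4-one | O=C1c2c(O)cc(O)cc2O[C@H](c2ccc(O)cc2)[C@H]1c1c(-c2ccc(O)cc2)oc2cc(O)cc(O)c2c1=O | target

## Step count and uncertain steps

Total: 13 steps. Longest linear sequence: 9 steps (3 to 20 through steps 2, 3, 4, 5, 6, 10, 11, 12 and 13).

**Step 11 (key step, proposed new method).**
- What may go wrong: racemisation of 16 may lag behind ring closure, so that the reaction becomes a plain kinetic resolution and the slow enantiomer leaks into the 2R series. The catalyst may discriminate poorly between the two C2 enantiomers. Carbene addition to the di-ortho-oxygenated aldehyde may be so slow that the dienolate is diverted into aldol addition to the aldehyde.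
- Fallback with known chemistry: from 16, ring C is closed without induction by an achiral thiazolylidene carbene (3-benzyl-5-(2-hydroxyethyl)-4-methylthiazol-3-ium chloride, Et3N, 1,4-dioxane, 70 °C), an established Stetter closure to chroman-4-ones. This gives the racemic trans chromanone rac-(2S*,3R*)-5,7-bis(benzyloxy)-2-[4-(benzyloxy)phenyl]-3-{1-[4-(benzyloxy)phenyl]-3-[2,4-bis(benzyloxy)-6-(methoxymethoxy)phenyl]-1,3-dioxopropan-2-yl}chroman-4-one F1, the amine equilibrating C3 to trans. Preparative chromatography on a chiral stationary phase (immobilised amylose tris(3,5-dimethylphenylcarbamate)) then separates the (2S,3R) enantiomer, which is 17, where the route is rejoined.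

**Step 10.**
- What may go wrong: the condensation is reversible and may stall, because the enolisable aldehyde is drawn off into its enamine and self-condensation while the bulky diketone adds slowly; the exposed alkylidene diketone can also be eroded by conjugate addition of amine or of a second diketone.
- Fallback: from 9 and 14, the adduct is trapped by hydride as it forms in a proline-catalysed three-component reductive alkylation ((S)-proline, diethyl 2,6-dimethyl-1,4-dihydropyridine-3,5-dicarboxylate, CH2Cl2, rt). This gives the saturated diketone 2-{2-[3,5-bis(benzyloxy)-2-(dimethoxymethyl)phenoxy]-2-[4-(benzyloxy)phenyl]ethyl}-1-[2,4-bis(benzyloxy)-6-(methoxymethoxy)phenyl]-3-[4-(benzyloxy)phenyl]propane-1,3-dione F2. Selenenylation (PhSeCl, pyridine, CH2Cl2, 0 °C) gives the 2-(phenylselanyl) diketone F3. Oxidation (NaIO4, NaHCO3, aq. THF) and syn-elimination of the selenoxide, which can only remove a C3 hydrogen, re-forms the C3=C3'' double bond and gives 15, which is hydrolysed to 16 as in step 10.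

**Step 6.**
- What may go wrong: over-reduction to the primary alcohol, or Lewis-acid-assisted ionisation of the dimethyl acetal to the highly stabilised trialkoxybenzyl oxocarbenium ion followed by hydride capture.
- Fallback: from 8, the ester is reduced fully with LiBH4 (THF, 0 °C to rt), which has no Lewis acidity towards the acetal, to 2-[3,5-bis(benzyloxy)-2-(dimethoxymethyl)phenoxy]-2-[4-(benzyloxy)phenyl]ethan-1-ol F4. This is oxidised under basic conditions (Parikh–Doering oxidation: SO3·pyridine, DMSO, i-Pr2NEt, CH2Cl2, 0 °C) to 9.

**Step 12.**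
- What may go wrong: if dehydration to the hindered, tetrasubstituted C2''=C3'' alkene needs forcing acid, acid-driven furan formation across the 1,4-dicarbonyl unit (C4 with a diketone carbonyl, Paal–Knorr type) and acid-mediated opening of ring C with loss of configuration at C2 may compete.
- Fallback: from 17, all ethers are removed at low temperature with BCl3 and pentamethylbenzene (CH2Cl2, −78 °C), which cleaves the methoxymethyl and the six benzyl ethers with the arene trapping the benzyl cations. The methanol quench liberates (2S,3R)-5,7-dihydroxy-2-(4-hydroxyphenyl)-3-[1-(4-hydroxyphenyl)-1,3-dioxo-3-(2,4,6-trihydroxyphenyl)propan-2-yl]chroman-4-one F5. With the 5-hydroxyl now hydrogen-bonded to C4, that carbonyl is less electrophilic and less enolisable, and F5 cyclodehydrates in the dilute methanolic HCl of the quench at rt to give 20 directly; steps 12 and 13 are thereby merged.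

## Further compounds

F1 | step 11 | rac-(2S*,3R*)-5,7-bis(benzyloxy)-2-[4-(benzyloxy)phenyl]-3-{1-[4-(benzyloxy)phenyl]-3-[2,4-bis(benzyloxy)-6-(methoxymethoxy)phenyl]-1,3-dioxopropan-2-yl}chroman-4-one (racemate, both enantiomers written) | O=C1c2c(OCc3ccccc3)cc(OCc3ccccc3)cc2O[C@H](c2ccc(OCc3ccccc3)cc2)[C@H]1C(C(=O)c1ccc(OCc2ccccc2)cc1)C(=O)c1c(OCOC)cc(OCc2ccccc2)cc1OCc1ccccc1.O=C1c2c(OCc3ccccc3)cc(OCc3ccccc3)cc2O[C@@H](c2ccc(OCc3ccccc3)cc2)[C@@H]1C(C(=O)c1ccc(OCc2ccccc2)cc1)C(=O)c1c(OCOC)cc(OCc2ccccc2)cc1OCc1ccccc1
F2 | step 10 | 2-{2-[3,5-bis(benzyloxy)-2-(dimethoxymethyl)phenoxy]-2-[4-(benzyloxy)phenyl]ethyl}-1-[2,4-bis(benzyloxy)-6-(methoxymethoxy)phenyl]-3-[4-(benzyloxy)phenyl]propane-1,3-dione (stereocentres not defined) | COC(OC)c1c(OC(CC(C(=O)c2ccc(OCc3ccccc3)cc2)C(=O)c2c(OCOC)cc(OCc3ccccc3)cc2OCc2ccccc2)c2ccc(OCc3ccccc3)cc2)cc(OCc2ccccc2)cc1OCc1ccccc1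
F3 | step 10 | 2-{2-[3,5-bis(benzyloxy)-2-(dimethoxymethyl)phenoxy]-2-[4-(benzyloxy)phenyl]ethyl}-1-[2,4-bis(benzyloxy)-6-(methoxymethoxy)phenyl]-3-[4-(benzyloxy)phenyl]-2-(phenylselanyl)propane-1,3-dione (stereocentres not defined) | COC(OC)c1c(OC(CC([Se]c2ccccc2)(C(=O)c2ccc(OCc3ccccc3)cc2)C(=O)c2c(OCOC)cc(OCc3ccccc3)cc2OCc2ccccc2)c2ccc(OCc3ccccc3)cc2)cc(OCc2ccccc2)cc1OCc1ccccc1
F4 | step 6 | 2-[3,5-bis(benzyloxy)-2-(dimethoxymethyl)phenoxy]-2-[4-(benzyloxy)phenyl]ethan-1-ol (racemic) | OCC(Oc1cc(OCc2ccccc2)cc(OCc2ccccc2)c1C(OC)OC)c1ccc(OCc2ccccc2)cc1
F5 | step 12 | (2S,3R)-5,7-dihydroxy-2-(4-hydroxyphenyl)-3-[1-(4-hydroxyphenyl)-1,3-dioxo-3-(2,4,6-trihydroxyphenyl)propan-2-yl]chroman-4-one | O=C1c2c(O)cc(O)cc2O[C@H](c2ccc(O)cc2)[C@H]1C(C(=O)c1ccc(O)cc1)C(=O)c1c(O)cc(O)cc1O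
A1 | alternative 1 | (E)-3-[4-(benzyloxy)phenyl]-2-{2-[4-(benzyloxy)phenyl]-5,7-dihydroxy-4-oxo-4H-chromen-3-yl}-1-(2,4,6-trihydroxyphenyl)prop-2-en-1-one | O=C(c1c(O)cc(O)cc1O)/C(=C/c1ccc(OCc2ccccc2)cc1)c1c(-c2ccc(OCc3ccccc3)cc2)oc2cc(O)cc(O)c2c1=O
A2 | alternative 2 | 5,5'',7,7''-tetrakis(benzyloxy)-2,2''-bis[4-(benzyloxy)phenyl]-3,3''-bi(4H-chromen-4-one) | O=c1c(-c2c(-c3ccc(OCc4ccccc4)cc3)oc3cc(OCc4ccccc4)cc(OCc4ccccc4)c3c2=O)c(-c2ccc(OCc3ccccc3)cc2)oc2cc(OCc3ccccc3)cc(OCc3ccccc3)c12
A3 | alternative 3 | (2S,3R)-5,7-bis(benzyloxy)-3-{5,7-bis(benzyloxy)-2-[4-(benzyloxy)phenyl]-4-oxo-4H-chromen-3-yl}-2-[4-(benzyloxy)phenyl]chroman-4-one | O=C1c2c(OCc3ccccc3)cc(OCc3ccccc3)cc2O[C@H](c2ccc(OCc3ccccc3)cc2)[C@H]1c1c(-c2ccc(OCc3ccccc3)cc2)oc2cc(OCc3ccccc3)cc(OCc3ccccc3)c2c1=O
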